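**Plan**

- Cuts: the tetraene is cut at C2'–C3' and C4'–C5' (tetraenyl chain numbered from the lactone) into a lactone vinyl iodide, a two-carbon distannane and a pyran bromodiene. In the lactone (ring numbered O1, C2(=O), C3, C4, C5) the O1–C5 and C3–C4 bonds are cut together, giving an acyclic (S)-allylic propanoate that carries an enyne.
- Enabling feature: C4 is a quaternary carbon that bears an alkenyl group next to C3(H)(CH3)–C2(=O)O, a Claisen retron. C5 and its side-chain carbon C(CH3)CO2CH3 are treated as a former alkyne, so the acid released by the [3,3] shift is a 4-alkynoic acid that closes 5-exo-dig while CO and methanol add the ester.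
- Forward: enyne propanoate → one-pot Ireland–Claisen and palladium-catalysed cyclising methoxycarbonylation → ozonolysis → hydrogenation (removes the extra unsaturation) → Takai iodide → dienylstannane. The pyran is built by asymmetric epoxidation, epoxide opening with a phosphono acid, ring-closing Horner–Wadsworth–Emmons reaction and C-methylation; the halves are joined by Stille coupling.
- Stereochemistry: C3 and C4 come from (S)-lactaldehyde by chair chirality transfer. C5 and the side-chain carbon come from the E enol-lactone geometry and syn addition of H2 opposite the two methyls. Pyran C2 and C3 come from Sharpless epoxidation and invertive opening, and C6 from pseudo-axial methyl transfer. Alkene geometries come from Wittig, Claisen, Takai, carboalumination and Stille steps.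

Key step: step 6

Assumption: compounds 1 and 16, 2-(triphenylphosphoranylidene)propanal, (E)-1,2-bis(tributylstannyl)ethene and (E)-1-bromo-2-iodoethene are taken as purchasable; the tertiary hydroxyl of the pyran is carried unprotected.

**Route**

Step 1
Reactants: 1 (S)-2-[(tert-butyldimethylsilyl)oxy]propanal
Product: 2 (S,E)-4-[(tert-butyldimethylsilyl)oxy]-2-methylpent-2-enal
Conditions: Ph3P=C(CH3)CHO, toluene, 80 °C
Reagents that add atoms: 2-(triphenylphosphoranylidene)propanal, CC(C=O)=P(c1ccccc1)(c1ccccc1)c1ccccc1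
Why: Wittig olefination with a stabilized formyl ylide should give the E trisubstituted enal and leave the silyloxy stereocentre of 1 untouched.

Step 2
Reactants: 2 (S,E)-4-[(tert-butyldimethylsilyl)oxy]-2-methylpent-2-enal
Product: 3 (S,E)-tert-butyl[(6,6-dibromo-4-methylhexa-3,5-dien-2-yl)oxy]dimethylsilane
Conditions: CBr4, PPh3, CH2Cl2, 0 °C
Reagents that add atoms: carbon tetrabromide, BrC(Br)(Br)Br
Why: Corey–Fuchs (Ramirez) dibromo-olefination turns the formyl group into the 1,1-dibromoalkene that is the alkyne precursor; no stereocentre is formed.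

Step 3
Reactants: 3 (S,E)-tert-butyl[(6,6-dibromo-4-methylhexa-3,5-dien-2-yl)oxy]dimethylsilane
Product: 5 (S,E)-tert-butyldimethyl[(4-methylhept-3-en-5-yn-2-yl)oxy]silane, via lithium acetylide 4 (not isolated)
Conditions: n-BuLi (2.1 equiv), THF, −78 °C; then CH3I, DMPU, −78 → 23 °C
Reagents that add atoms: iodomethane, CI
Why: Bromine–lithium exchange and Fritsch–Buttenberg–Wiechell shift (second Corey–Fuchs stage) should give acetylide 4, whose C-methylation installs the future C-methyl of the propanoate side chain.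

Step 4
Reactants: 5 (S,E)-tert-butyldimethyl[(4-methylhept-3-en-5-yn-2-yl)oxy]silane
Product: 6 (S,E)-4-methylhept-3-en-5-yn-2-ol
Conditions: Bu4NF, THF, 0 → 23 °C
Reagents that add atoms: none
Why: Fluoride-induced silyl ether cleavage frees the allylic alcohol without affecting the enyne or the carbinol configuration.

Step 5
Reactants: 6 (S,E)-4-methylhept-3-en-5-yn-2-ol
Product: 7 (S,E)-4-methylhept-3-en-5-yn-2-yl propanoate
Conditions: EtCOCl, pyridine, DMAP (cat.), CH2Cl2, 0 °C
Reagents that add atoms: propanoyl chloride, CCC(=O)Cl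
Why: Pyridine/DMAP acylation of the secondary allylic alcohol gives the Ireland–Claisen substrate with retention at the carbinol carbon.

Step 6
Reactants: 7 (S,E)-4-methylhept-3-en-5-yn-2-yl propanoate
Product: 11 methyl (E)-2-[(3R,4R)-3,4-dimethyl-5-oxo-3-[(E)-prop-1-en-1-yl]dihydrofuran-2(3H)-ylidene]propanoate, via silyl ketene acetal 8 (not isolated), via silyl ester 9 (not isolated), via alkynoic acid 10 (not isolated)
Conditions: LiN(iPr)2, THF, −78 °C; Me3SiCl, −78 → 55 °C; then, same flask, MeOH, PdCl2(MeCN)2 (5 mol %), p-benzoquinone, CO (1 atm), 0 → 23 °C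
Reagents that add atoms: carbon monoxide, [C-]#[O+]; methanol, CO
Why: Kinetic enolisation and O-silylation give the E ketene acetal 8, whose chair [3,3] shift (Ireland–Claisen rearrangement) forms the C3–C4 bond, and methanol then frees acid 10 from silyl ester 9. Divalent palladium activates the alkyne, the carboxylate attacks anti in a 5-exo-dig closure that forms the O1–C5 bond, and the vinylpalladium inserts CO and is methanolysed, with p-benzoquinone reoxidising zerovalent palladium. The closest known reaction types are the Ireland–Claisen rearrangement and the palladium-catalysed oxidative cyclisation–alkoxycarbonylation of alkynes carrying an O–H nucleophile. C3 and C4 are set together by the chair transition state: the carbinol methyl of the (S)-ester sits equatorial, the ketene acetal methyl is cis to the allylic oxygen, and the E alkene places the alkynyl group equatorial, which should give 2R,3R in acid 10. The step needs alkyne-over-alkene and 5-exo-over-6-endo selectivity, which the higher affinity of palladium for the alkyne and the geminal substitution at C4 should secure. The anti addition fixes the E enol-lactone geometry on which step 8 relies.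

Step 7
Reactants: 11 methyl (E)-2-[(3R,4R)-3,4-dimethyl-5-oxo-3-[(E)-prop-1-en-1-yl]dihydrofuran-2(3H)-ylidene]propanoate
Product: 12 methyl (E)-2-[(3R,4R)-3-formyl-3,4-dimethyl-5-oxodihydrofuran-2(3H)-ylidene]propanoate
Conditions: O3 (1 equiv), CH2Cl2, −78 °C; then Me2S
Reagents that add atoms: ozone, [O-][O+]=O
Why: Ozonolysis with reductive work-up should cleave the electron-richer 1,2-disubstituted propenyl group in preference to the tetrasubstituted, acceptor-substituted enol-lactone double bond, unveiling the aldehyde on C4.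

Step 8
Reactants: 12 methyl (E)-2-[(3R,4R)-3-formyl-3,4-dimethyl-5-oxodihydrofuran-2(3H)-ylidene]propanoate
Product: 13 methyl (R)-2-[(2S,3R,4R)-3-formyl-3,4-dimethyl-5-oxotetrahydrofuran-2-yl]propanoate
Conditions: H2 (4 atm), 5% Rh/Al2O3, EtOAc, 23 °C
Reagents that add atoms: none
Why: Heterogeneous hydrogenation should add both hydrogens syn from the ring face that carries only the formyl group and C3–H, opposite the C3 and C4 methyls, so that C5 becomes S and, because the double bond is E, the side-chain carbon becomes R.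

Step 9
Reactants: 13 methyl (R)-2-[(2S,3R,4R)-3-formyl-3,4-dimethyl-5-oxotetrahydrofuran-2-yl]propanoate
Product: 14 methyl (R)-2-[(2S,3S,4R)-3-[(E)-2-iodoethenyl]-3,4-dimethyl-5-oxotetrahydrofuran-2-yl]propanoate
Conditions: CrCl2, CHI3, THF, 0 → 23 °C
Reagents that add atoms: iodoform, IC(I)I
Why: Takai olefination converts the hindered, non-enolisable aldehyde into the E vinyl iodide without base, so the β-acyloxy ester and the epimerisable centres are not endangered.

Step 10
Reactants: 14 methyl (R)-2-[(2S,3S,4R)-3-[(E)-2-iodoethenyl]-3,4-dimethyl-5-oxotetrahydrofuran-2-yl]propanoate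
Product: 15 methyl (R)-2-[(2S,3R,4R)-3,4-dimethyl-5-oxo-3-[(1E,3E)-4-(tributylstannyl)buta-1,3-dien-1-yl]tetrahydrofuran-2-yl]propanoate
Conditions: (E)-Bu3SnCH=CHSnBu3 (3 equiv), PdCl2(MeCN)2 (5 mol %), DMF, 23 °C
Reagents that add atoms: (E)-1,2-bis(tributylstannyl)ethene, CCCC[Sn](CCCC)(CCCC)/C=C/[Sn](CCCC)(CCCC)CCCC
Why: Stille coupling of the vinyl iodide with an excess of the distannane should stop at mono-coupling and give the E,E dienylstannane with retention of both alkene geometries.

Step 11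
Reactants: 16 3-(trimethylsilyl)prop-2-ynal
Product: 17 (E)-2-methyl-5-(trimethylsilyl)pent-2-en-4-ynal
Conditions: Ph3P=C(CH3)CHO, CH2Cl2, 23 °C
Reagents that add atoms: 2-(triphenylphosphoranylidene)propanal, CC(C=O)=P(c1ccccc1)(c1ccccc1)c1ccccc1
Why: Wittig olefination with the stabilized ylide should give the E enynal, with the alkynyl group cis to the methyl, as the epoxidation route requires.

Step 12
Reactants: 17 (E)-2-methyl-5-(trimethylsilyl)pent-2-en-4-ynal
Product: 18 (E)-2-methyl-5-(trimethylsilyl)pent-2-en-4-yn-1-ol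
Conditions: NaBH4, CeCl3·7H2O, MeOH, −40 °C
Reagents that add atoms: none
Why: Luche reduction gives clean 1,2-reduction of the conjugated aldehyde to the allylic alcohol without touching the alkene geometry.

Step 13
Reactants: 18 (E)-2-methyl-5-(trimethylsilyl)pent-2-en-4-yn-1-ol
Product: 19 [(2R,3R)-2-methyl-3-[(trimethylsilyl)ethynyl]oxiran-2-yl]methanol
Conditions: Ti(OiPr)4 (cat.), D-(−)-diethyl tartrate, t-BuOOH, 4 Å MS, CH2Cl2, −20 °C
Reagents that add atoms: tert-butyl hydroperoxide, CC(C)(C)OO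
Why: Sharpless asymmetric epoxidation of the E trisubstituted allylic alcohol sets both epoxide carbons (2R,3R) through the face selection of the D-(−)-tartrate catalyst.

Step 14
Reactants: 19 [(2R,3R)-2-methyl-3-[(trimethylsilyl)ethynyl]oxiran-2-yl]methanol
Product: 20 (2R,3S)-1,2-dihydroxy-2-methyl-5-(trimethylsilyl)pent-4-yn-3-yl 2-(diethoxyphosphoryl)propanoate
Conditions: Ti(OiPr)4 (1.5 equiv), (EtO)2P(O)CH(CH3)CO2H, CH2Cl2, 23 °C
Reagents that add atoms: 2-(diethoxyphosphoryl)propanoic acid, CCOP(=O)(OCC)C(C)C(=O)O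
Why: Ti(OiPr)4-mediated opening of the 2,3-epoxy alcohol by the carboxylic acid should occur at C3 (propargylic, remote from the titanium-bound carbinol) with inversion, which gives the anti relation between the future ring-oxygen carbon and the tertiary carbinol.

Step 15
Reactants: 20 (2R,3S)-1,2-dihydroxy-2-methyl-5-(trimethylsilyl)pent-4-yn-3-yl 2-(diethoxyphosphoryl)propanoate
Product: 21 (2S,3S)-2-hydroxy-2-methyl-1-oxo-5-(trimethylsilyl)pent-4-yn-3-yl 2-(diethoxyphosphoryl)propanoate
Conditions: PhI(OAc)2, TEMPO (10 mol %), CH2Cl2, 23 °C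
Reagents that add atoms: none
Why: Oxoammonium (TEMPO) oxidation is selective for the primary alcohol, while the tertiary alcohol cannot be oxidised and the quaternary α-carbon cannot epimerise.

Step 16
Reactants: 21 (2S,3S)-2-hydroxy-2-methyl-1-oxo-5-(trimethylsilyl)pent-4-yn-3-yl 2-(diethoxyphosphoryl)propanoate
Product: 22 (5R,6S)-5-hydroxy-3,5-dimethyl-6-[(trimethylsilyl)ethynyl]-5,6-dihydro-2H-pyran-2-one
Conditions: LiCl, i-Pr2NEt, MeCN, 23 °C
Reagents that add atoms: none
Why: Intramolecular Horner–Wadsworth–Emmons olefination under Masamune–Roush conditions closes the six-membered unsaturated lactone; the ring enforces the Z alkene and only the secondary oxygen carries the phosphonate.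

Step 17
Reactants: 22 (5R,6S)-5-hydroxy-3,5-dimethyl-6-[(trimethylsilyl)ethynyl]-5,6-dihydro-2H-pyran-2-one
Product: 24 (5R,6S)-5-hydroxy-3,5-dimethyl-6-[(trimethylsilyl)ethynyl]-5,6-dihydro-2H-pyran-2-yl acetate, via lactol aluminate 23 (not isolated)
Conditions: i-Bu2AlH (2.3 equiv), CH2Cl2, −78 °C; then Ac2O, pyridine, DMAP, −78 → −20 °C
Reagents that add atoms: acetic anhydride, CC(=O)OC(C)=O
Why: Low-temperature hydride reduction stops at the lactol aluminate and acetylation in the same flask (reductive acetylation) should trap the anomeric oxygen, leaving the hindered tertiary alkoxide to be freed on work-up.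

Step 18
Reactants: 24 (5R,6S)-5-hydroxy-3,5-dimethyl-6-[(trimethylsilyl)ethynyl]-5,6-dihydro-2H-pyran-2-yl acetate
Product: 25 (2S,3R,6S)-3,5,6-trimethyl-2-[(trimethylsilyl)ethynyl]-3,6-dihydro-2H-pyran-3-ol
Conditions: AlMe3 (4 equiv), CH2Cl2, −78 → −20 °C
Reagents that add atoms: trimethylaluminium, C[Al](C)C
Why: AlMe3 ionises the allylic acetal acetate to the cyclic oxocarbenium ion and should transfer methyl pseudo-axially at the anomeric carbon, anti to the C2 alkynyl group (C-glycosidation type), which gives the 2,6-trans ring with C6 as S.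

Step 19
Reactants: 25 (2S,3R,6S)-3,5,6-trimethyl-2-[(trimethylsilyl)ethynyl]-3,6-dihydro-2H-pyran-3-ol
Product: 26 (2S,3R,6S)-2-ethynyl-3,5,6-trimethyl-3,6-dihydro-2H-pyran-3-ol
Conditions: K2CO3, MeOH, 23 °C
Reagents that add atoms: none
Why: Methanolic carbonate protodesilylation of the alkynylsilane frees the terminal alkyne without affecting the ring stereocentres.

Step 20
Reactants: 26 (2S,3R,6S)-2-ethynyl-3,5,6-trimethyl-3,6-dihydro-2H-pyran-3-ol
Product: 28 (2S,3R,6S)-2-[(2E,4E)-5-bromopenta-2,4-dien-2-yl]-3,5,6-trimethyl-3,6-dihydro-2H-pyran-3-ol, via alkenylalane 27 (not isolated)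
Conditions: AlMe3 (3 equiv), Cp2ZrCl2 (0.3 equiv), ClCH2CH2Cl, 0 → 23 °C; then (E)-BrCH=CHI, Pd(PPh3)4 (5 mol %), ZnCl2, THF, 23 °C
Reagents that add atoms: trimethylaluminium, C[Al](C)C; (E)-1-bromo-2-iodoethene, Br/C=C/I
Why: Zirconium-catalysed syn carboalumination (Negishi) puts methyl on the internal and aluminium on the terminal alkyne carbon, and palladium-catalysed cross-coupling at the C–I bond of the dihaloethene then gives the E,E bromodiene with retention.

Step 21
Reactants: 15 methyl (R)-2-[(2S,3R,4R)-3,4-dimethyl-5-oxo-3-[(1E,3E)-4-(tributylstannyl)buta-1,3-dien-1-yl]tetrahydrofuran-2-yl]propanoate; 28 (2S,3R,6S)-2-[(2E,4E)-5-bromopenta-2,4-dien-2-yl]-3,5,6-trimethyl-3,6-dihydro-2H-pyran-3-ol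
Product: 29 methyl (R)-2-[(2S,3R,4R)-3-[(1E,3E,5E,7E)-8-[(2S,3R,6S)-3-hydroxy-3,5,6-trimethyl-3,6-dihydro-2H-pyran-2-yl]nona-1,3,5,7-tetraen-1-yl]-3,4-dimethyl-5-oxotetrahydrofuran-2-yl]propanoate
Conditions: Pd2(dba)3 (5 mol %), AsPh3, DMF, 40 °C, dark
Reagents that add atoms: none
Why: Stille coupling joins the dienylstannane and the bromodiene with retention of all alkene geometries under neutral conditions that the lactone, the β-acyloxy ester and the tertiary allylic alcohol should tolerate.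

**Compound list**

1 | (S)-2-[(tert-butyldimethylsilyl)oxy]propanal | C[C@H](O[Si](C)(C)C(C)(C)C)C=O | starting material
2 | (S,E)-4-[(tert-butyldimethylsilyl)oxy]-2-methylpent-2-enal | C[C@H](O[Si](C)(C)C(C)(C)C)/C=C(\C)C=O | intermediate
3 | (S,E)-tert-butyl[(6,6-dibromo-4-methylhexa-3,5-dien-2-yl)oxy]dimethylsilane | C[C@H](O[Si](C)(C)C(C)(C)C)/C=C(\C)C=C(Br)Br | intermediate
4 | lithium (S,E)-5-[(tert-butyldimethylsilyl)oxy]-3-methylhex-3-en-1-yn-1-ide | C[C@H](O[Si](C)(C)C(C)(C)C)/C=C(\C)C#C[Li] | intermediate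
5 | (S,E)-tert-butyldimethyl[(4-methylhept-3-en-5-yn-2-yl)oxy]silane | C[C@H](O[Si](C)(C)C(C)(C)C)/C=C(\C)C#CC | intermediate
6 | (S,E)-4-methylhept-3-en-5-yn-2-ol | C[C@H](O)/C=C(\C)C#CC | intermediate
7 | (S,E)-4-methylhept-3-en-5-yn-2-yl propanoate | CCC(=O)O[C@@H](C)/C=C(\C)C#CC | intermediate
8 | trimethyl{[(E)-1-{[(S,E)-4-methylhept-3-en-5-yn-2-yl]oxy}prop-1-en-1-yl]oxy}silane | C/C=C(\O[C@@H](C)/C=C(\C)C#CC)O[Si](C)(C)C | intermediate
9 | trimethylsilyl (2R,3R,E)-2,3-dimethyl-3-(prop-1-yn-1-yl)hex-4-enoate | C[Si](C)(C)OC(=O)[C@H](C)[C@@](C#CC)(C)/C=C/C | intermediate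
10 | (2R,3R,E)-2,3-dimethyl-3-(prop-1-yn-1-yl)hex-4-enoic acid | OC(=O)[C@H](C)[C@@](C#CC)(C)/C=C/C | intermediate
11 | methyl (E)-2-[(3R,4R)-3,4-dimethyl-5-oxo-3-[(E)-prop-1-en-1-yl]dihydrofuran-2(3H)-ylidene]propanoate | COC(=O)/C(C)=C1/OC(=O)[C@H](C)[C@@]1(C)/C=C/C | intermediate
12 | methyl (E)-2-[(3R,4R)-3-formyl-3,4-dimethyl-5-oxodihydrofuran-2(3H)-ylidene]propanoate | COC(=O)/C(C)=C1/OC(=O)[C@H](C)[C@@]1(C)C=O | intermediate
13 | methyl (R)-2-[(2S,3R,4R)-3-formyl-3,4-dimethyl-5-oxotetrahydrofuran-2-yl]propanoate | COC(=O)[C@H](C)[C@@H]1OC(=O)[C@H](C)[C@@]1(C)C=O | intermediate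
14 | methyl (R)-2-[(2S,3S,4R)-3-[(E)-2-iodoethenyl]-3,4-dimethyl-5-oxotetrahydrofuran-2-yl]propanoate | COC(=O)[C@H](C)[C@@H]1OC(=O)[C@H](C)[C@@]1(C)/C=C/I | intermediate
15 | methyl (R)-2-[(2S,3R,4R)-3,4-dimethyl-5-oxo-3-[(1E,3E)-4-(tributylstannyl)buta-1,3-dien-1-yl]tetrahydrofuran-2-yl]propanoate | COC(=O)[C@H](C)[C@@H]1OC(=O)[C@H](C)[C@@]1(C)/C=C/C=C/[Sn](CCCC)(CCCC)CCCC | intermediate
16 | 3-(trimethylsilyl)prop-2-ynal | C[Si](C)(C)C#CC=O | starting material
17 | (E)-2-methyl-5-(trimethylsilyl)pent-2-en-4-ynal | O=C/C(C)=C/C#C[Si](C)(C)C | intermediate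
18 | (E)-2-methyl-5-(trimethylsilyl)pent-2-en-4-yn-1-ol | OC/C(C)=C/C#C[Si](C)(C)C | intermediate
19 | [(2R,3R)-2-methyl-3-[(trimethylsilyl)ethynyl]oxiran-2-yl]methanol | OC[C@@]1(C)O[C@@H]1C#C[Si](C)(C)C | intermediate
20 | (2R,3S)-1,2-dihydroxy-2-methyl-5-(trimethylsilyl)pent-4-yn-3-yl 2-(diethoxyphosphoryl)propanoate | C[Si](C)(C)C#C[C@H](OC(=O)C(C)P(=O)(OCC)OCC)[C@](C)(O)CO | intermediate
21 | (2S,3S)-2-hydroxy-2-methyl-1-oxo-5-(trimethylsilyl)pent-4-yn-3-yl 2-(diethoxyphosphoryl)propanoate | C[Si](C)(C)C#C[C@H](OC(=O)C(C)P(=O)(OCC)OCC)[C@](C)(O)C=O | intermediate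
22 | (5R,6S)-5-hydroxy-3,5-dimethyl-6-[(trimethylsilyl)ethynyl]-5,6-dihydro-2H-pyran-2-one | C[Si](C)(C)C#C[C@@H]1OC(=O)C(C)=C[C@@]1(C)O | intermediate
23 | bis(diisobutylaluminium) alkoxide of (5R,6S)-3,5-dimethyl-6-[(trimethylsilyl)ethynyl]-5,6-dihydro-2H-pyran-2,5-diol | C[Si](C)(C)C#C[C@@H]1OC(O[Al](CC(C)C)CC(C)C)C(C)=C[C@@]1(C)O[Al](CC(C)C)CC(C)C | intermediate
24 | (5R,6S)-5-hydroxy-3,5-dimethyl-6-[(trimethylsilyl)ethynyl]-5,6-dihydro-2H-pyran-2-yl acetate (both anomers) | C[Si](C)(C)C#C[C@@H]1OC(OC(C)=O)C(C)=C[C@@]1(C)O | intermediate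
25 | (2S,3R,6S)-3,5,6-trimethyl-2-[(trimethylsilyl)ethynyl]-3,6-dihydro-2H-pyran-3-ol | C[Si](C)(C)C#C[C@@H]1O[C@@H](C)C(C)=C[C@@]1(C)O | intermediate
26 | (2S,3R,6S)-2-ethynyl-3,5,6-trimethyl-3,6-dihydro-2H-pyran-3-ol | C#C[C@@H]1O[C@@H](C)C(C)=C[C@@]1(C)O | intermediate
27 | dimethyl[(E)-2-[(2S,3R,6S)-3-(dimethylalumanyloxy)-3,5,6-trimethyl-3,6-dihydro-2H-pyran-2-yl]prop-1-en-1-yl]alumane | C[Al](C)/C=C(\C)[C@@H]1O[C@@H](C)C(C)=C[C@@]1(C)O[Al](C)C | intermediate
28 | (2S,3R,6S)-2-[(2E,4E)-5-bromopenta-2,4-dien-2-yl]-3,5,6-trimethyl-3,6-dihydro-2H-pyran-3-ol | Br/C=C/C=C(\C)[C@@H]1O[C@@H](C)C(C)=C[C@@]1(C)O | intermediate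
29 | methyl (R)-2-[(2S,3R,4R)-3-[(1E,3E,5E,7E)-8-[(2S,3R,6S)-3-hydroxy-3,5,6-trimethyl-3,6-dihydro-2H-pyran-2-yl]nona-1,3,5,7-tetraen-1-yl]-3,4-dimethyl-5-oxotetrahydrofuran-2-yl]propanoate | COC(=O)[C@H](C)[C@@H]1OC(=O)[C@H](C)[C@@]1(C)/C=C/C=C/C=C/C=C(\C)[C@@H]1O[C@@H](C)C(C)=C[C@@]1(C)O | target

**Step count and risks**

Total step count: 21. Longest linear sequence: 11 steps (steps 1–10 and 21; the pyran branch, steps 11–20 and 21, is equally long).

Steps most likely to fail:

Step 6. The palladium stage may be slowed by amine and lithium salts carried over from the rearrangement, or the acid may partition to oxypalladation of the propenyl group or to 6-endo closure. Incomplete control of enolate geometry would also erode the C3/C4 relationship. Fallback: setting out from 7, the Ireland–Claisen rearrangement is run alone and acid 10 is isolated after acidic aqueous work-up. Cyclisation of 10 with AuCl(PPh3)/AgOTf (cat.) and N-iodosuccinimide in MeCN (anti oxyauration, then iododeauration, selective for the alkyne) should give (3R,4R,E)-5-(1-iodoethylidene)-3,4-dimethyl-4-[(E)-prop-1-en-1-yl]dihydrofuran-2(3H)-one F1. Methoxycarbonylation of F1 (PdCl2(PPh3)2, CO, MeOH, i-Pr2NEt, DMF, 23 °C) replaces iodine by the ester with retention and comes back to the route at 11.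

Step 8. Hydrogen may add slowly to the hindered tetrasubstituted double bond, with incomplete face selection or competing reduction of the aldehyde. Fallback: setting out from 12, NaBH4 in MeOH at −40 °C reduces only the aldehyde to methyl (E)-2-[(3S,4R)-3-(hydroxymethyl)-3,4-dimethyl-5-oxodihydrofuran-2(3H)-ylidene]propanoate F2. Hydroxyl-directed hydrogenation with [Ir(cod)(PCy3)(py)]PF6 and H2 in CH2Cl2 delivers hydrogen from the face of the hydroxymethyl group and gives methyl (R)-2-[(2S,3S,4R)-3-(hydroxymethyl)-3,4-dimethyl-5-oxotetrahydrofuran-2-yl]propanoate F3. Dess–Martin oxidation of F3 comes back to the route at 13.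

Step 18. Methyl transfer may occur at the allylic terminus instead of the anomeric carbon, the tertiary allylic hydroxyl may ionise, or the face selection may be weak. Fallback: setting out from 19, the methyl-bearing carbon is taken from the chiral pool and the ring is closed by metathesis. Ti(OiPr)4-mediated opening of the epoxide at C3 by (S)-3-methylbut-3-en-2-ol (inversion) gives (2R,3S)-2-methyl-3-{[(S)-3-methylbut-3-en-2-yl]oxy}-5-(trimethylsilyl)pent-4-yne-1,2-diol F4. PhI(OAc)2/TEMPO oxidation gives (2S,3S)-2-hydroxy-2-methyl-3-{[(S)-3-methylbut-3-en-2-yl]oxy}-5-(trimethylsilyl)pent-4-ynal F5. Wittig methylenation (Ph3P=CH2, THF) gives (3R,4S)-3-methyl-4-{[(S)-3-methylbut-3-en-2-yl]oxy}-6-(trimethylsilyl)hex-1-en-5-yn-3-ol F6. Ring-closing metathesis of F6 with the second-generation Grubbs catalyst (CH2Cl2, 40 °C) comes back to the route at 25.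

Further compounds
F1 | step 6 | (3R,4R,E)-5-(1-iodoethylidene)-3,4-dimethyl-4-[(E)-prop-1-en-1-yl]dihydrofuran-2(3H)-one | I/C(C)=C1/OC(=O)[C@H](C)[C@@]1(C)/C=C/C
F2 | step 8 | methyl (E)-2-[(3S,4R)-3-(hydroxymethyl)-3,4-dimethyl-5-oxodihydrofuran-2(3H)-ylidene]propanoate | COC(=O)/C(C)=C1/OC(=O)[C@H](C)[C@@]1(C)CO
F3 | step 8 | methyl (R)-2-[(2S,3S,4R)-3-(hydroxymethyl)-3,4-dimethyl-5-oxotetrahydrofuran-2-yl]propanoate | COC(=O)[C@H](C)[C@@H]1OC(=O)[C@H](C)[C@@]1(C)CO
F4 | step 18 | (2R,3S)-2-methyl-3-{[(S)-3-methylbut-3-en-2-yl]oxy}-5-(trimethylsilyl)pent-4-yne-1,2-diol | C[Si](C)(C)C#C[C@H](O[C@@H](C)C(C)=C)[C@](C)(O)CO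
F5 | step 18 | (2S,3S)-2-hydroxy-2-methyl-3-{[(S)-3-methylbut-3-en-2-yl]oxy}-5-(trimethylsilyl)pent-4-ynal | C[Si](C)(C)C#C[C@H](O[C@@H](C)C(C)=C)[C@](C)(O)C=O
F6 | step 18 | (3R,4S)-3-methyl-4-{[(S)-3-methylbut-3-en-2-yl]oxy}-6-(trimethylsilyl)hex-1-en-5-yn-3-ol | C[Si](C)(C)C#C[C@H](O[C@@H](C)C(C)=C)[C@](C)(O)C=C
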